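**Retrosynthetic overview**
- C7–OH: the (1S,2S)-threo alcohol comes from the racemic α-aryloxy ketone by one asymmetric transfer hydrogenation with dynamic kinetic resolution, which sets both stereocentres together.
- C7–C8 (key bond): the α-aryloxy ketone comes from veratraldehyde, used as an acyl anion (Breslow intermediate), adding to the oxygen-bearing carbon of an aryl vinyl ether (carbene-catalysed intermolecular hydroacylation).
- C8–O: the aryl vinyl ether comes from methyl vanillate by O-vinylation.
- No ring is formed; both benzene rings are bought intact.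

Assumption: the SMILES is read as (1S,2S), i.e. threo, (7S,8S) in neolignan numbering; the thiazolium and ruthenium catalysts are bought.

**Step 1**
Reactants: 1 methyl vanillate (methyl 4-hydroxy-3-methoxybenzoate)
Product: 2 methyl 4-(ethenyloxy)-3-methoxybenzoate
Conditions: vinyl acetate (2 equiv), [Ir(cod)Cl]2 (1 mol%), Na2CO3 (0.6 equiv), toluene, 100 °C
Reagents that add atoms: vinyl acetate, C=COC(C)=O
Why: Iridium-catalysed transfer vinylation (vinyl exchange with vinyl acetate), with Na2CO3 scavenging the acetic acid so the acid-labile aryl vinyl ether survives; the ester and methyl ethers are inert and no stereocentre is formed.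

**Step 2**
Reactants: 2 methyl 4-(ethenyloxy)-3-methoxybenzoate; 3 veratraldehyde (3,4-dimethoxybenzaldehyde, 1.5 equiv, added slowly)
Product: 5 rac-methyl 4-{[1-(3,4-dimethoxyphenyl)-1-oxopropan-2-yl]oxy}-3-methoxybenzoate, via Breslow intermediate 4 (not isolated)
Conditions: 3-benzyl-5-(2-hydroxyethyl)-4-methylthiazolium chloride (20 mol%), DBU (25 mol%), 4 Å MS, m-xylene, 140 °C, sealed tube
Reagents that add atoms: none
Why: Proposed new method: the thiazol-2-ylidene adds to 3 to give Breslow intermediate 4 (an acyl anion equivalent), whose enol O–H protonates the terminal CH2 of the vinyl ether while its nucleophilic carbon bonds to the oxygen-bearing, oxocarbenium-like carbon (Markovnikov C–C bond formation), and collapse of the adduct returns the carbene and the α-aryloxy ketone with all atoms of 2 and 3 retained; the closest known reactions are the intramolecular thiazolium-catalysed addition of aldehyde-derived acyl anion equivalents to aryl enol ethers (benzofuranone synthesis, same regiochemistry) and the intermolecular carbene-catalysed hydroacylation of styrenes and cyclopropenes; homo-benzoin formation from the electron-rich aldehyde is reversible at 140 °C and should drain into the irreversible hydroacylation; C8 is formed racemic and stays epimerisable for step 3.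

**Step 3**
Reactants: 5 rac-methyl 4-{[1-(3,4-dimethoxyphenyl)-1-oxopropan-2-yl]oxy}-3-methoxybenzoate
Product: 6 methyl 4-{[(1S,2S)-1-(3,4-dimethoxyphenyl)-1-hydroxypropan-2-yl]oxy}-3-methoxybenzoate
Conditions: RuCl[(R,R)-TsDPEN](p-cymene) (2 mol%), HCO2H/Et3N (1:5 mol/mol, 3 equiv HCO2H), DBU (20 mol%), DMF, 40 °C
Reagents that add atoms: none
Why: Noyori–Ikariya asymmetric transfer hydrogenation run as a dynamic kinetic resolution: the amine base epimerises C8 through the enolate, the (R,R) catalyst delivers hydride to the carbonyl face that gives the (1S) carbinol, and only the (2S)-ketone presents that face in the Felkin–Anh arrangement (C–OAr anti to the incoming hydride), so the racemate should funnel to the threo (1S,2S) alcohol, as in the conversion of rac-benzoin to a single hydrobenzoin.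

**Compound list**
1 | methyl vanillate (methyl 4-hydroxy-3-methoxybenzoate) | COC(=O)c1ccc(O)c(OC)c1 | starting material
2 | methyl 4-(ethenyloxy)-3-methoxybenzoate | COC(=O)c1ccc(OC=C)c(OC)c1 | intermediate
3 | veratraldehyde (3,4-dimethoxybenzaldehyde) | COc1ccc(C=O)cc1OC | starting material
4 | Breslow intermediate: 3-benzyl-2-[(3,4-dimethoxyphenyl)(hydroxy)methylidene]-5-(2-hydroxyethyl)-4-methyl-2,3-dihydro-1,3-thiazole | COc1ccc(cc1OC)C(O)=C1SC(CCO)=C(C)N1Cc1ccccc1 | intermediate
5 | rac-methyl 4-{[1-(3,4-dimethoxyphenyl)-1-oxopropan-2-yl]oxy}-3-methoxybenzoate | COC(=O)c1ccc(OC(C)C(=O)c2ccc(OC)c(OC)c2)c(OC)c1 | intermediate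
6 | methyl 4-{[(1S,2S)-1-(3,4-dimethoxyphenyl)-1-hydroxypropan-2-yl]oxy}-3-methoxybenzoate (threo) | COC(=O)c1ccc(O[C@@H](C)[C@@H](O)c2ccc(OC)c(OC)c2)c(OC)c1 | target

**Total step count:** 3. **Longest linear sequence:** 3 (1 → 2 → 5 → 6).

**Steps most likely to fail, with fallbacks**

Step 2 (highest risk: untested intermolecular hydroacylation; possible failure by benzoin build-up, vinyl ether loss or wrong regiochemistry). The fallback sets out from 1 and comes back at 5, keeping the same bond and an aldehyde-derived acyl anion equivalent but coupling by a radical pathway. Compound 1 is O-alkylated with 2-bromopropanoic acid (NaH 2.2 equiv, THF/DMF, 0 °C to rt, acidic work-up) to give rac-2-[2-methoxy-4-(methoxycarbonyl)phenoxy]propanoic acid F1. F1 is esterified with N-hydroxyphthalimide (DIC, DMAP cat., CH2Cl2) to give rac-1,3-dioxoisoindolin-2-yl 2-[2-methoxy-4-(methoxycarbonyl)phenoxy]propanoate F2. F2 and 3 are then joined by carbene-catalysed decarboxylative radical acylation (N-2,6-diisopropylphenyl thiazolium precatalyst 10 mol%, Cs2CO3 20 mol%, DMSO, 60 °C). The carbene-bound enolate of 3 reduces F2 by single-electron transfer, and the ketyl radical couples with the α-aryloxyalkyl radical to give 5.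

Step 3 (risk: C8 epimerises too slowly, giving only a kinetic resolution, or erythro product leaks through). The fallback sets out from 3 and comes back at 6, fixing C8 before the reduction. Compound 3 and acetaldehyde undergo enzymatic cross-acyloin condensation (benzaldehyde lyase, thiamine diphosphate, MgSO4, phosphate buffer pH 8 with 20% DMSO, 30 °C) to give (2R)-1-(3,4-dimethoxyphenyl)-2-hydroxypropan-1-one F3. Mitsunobu etherification of F3 with 1 (PPh3, DIAD, toluene, 0 °C) inverts C8 to give methyl 4-{[(2S)-1-(3,4-dimethoxyphenyl)-1-oxopropan-2-yl]oxy}-3-methoxybenzoate F4. F4 is reduced under non-epimerising acidic conditions (RuCl[(R,R)-TsDPEN](p-cymene), HCO2H/Et3N 5:2, rt), catalyst and Felkin–Anh preference being matched, to give 6.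

Step 1 (risk: sluggish vinyl transfer to the electron-poor phenol, or acid-catalysed loss of the product). The fallback sets out from 1 and comes back at 2 by alkylation and elimination. Compound 1 is alkylated with excess 1,2-dibromoethane (K2CO3, MeCN, reflux) to give methyl 4-(2-bromoethoxy)-3-methoxybenzoate F5. E2 elimination of F5 (KOtBu, THF, 0 °C) gives 2.

**Further compounds**
F1 | step 2 | rac-2-[2-methoxy-4-(methoxycarbonyl)phenoxy]propanoic acid | COC(=O)c1ccc(OC(C)C(O)=O)c(OC)c1
F2 | step 2 | rac-1,3-dioxoisoindolin-2-yl 2-[2-methoxy-4-(methoxycarbonyl)phenoxy]propanoate | COC(=O)c1ccc(OC(C)C(=O)ON2C(=O)c3ccccc3C2=O)c(OC)c1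
F3 | step 3 | (2R)-1-(3,4-dimethoxyphenyl)-2-hydroxypropan-1-one | COc1ccc(cc1OC)C(=O)[C@@H](C)O
F4 | step 3 | methyl 4-{[(2S)-1-(3,4-dimethoxyphenyl)-1-oxopropan-2-yl]oxy}-3-methoxybenzoate | COC(=O)c1ccc(O[C@@H](C)C(=O)c2ccc(OC)c(OC)c2)c(OC)c1
F5 | step 1 | methyl 4-(2-bromoethoxy)-3-methoxybenzoate | COC(=O)c1ccc(OCCBr)c(OC)c1
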